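Conventions used below: the decalin is numbered C1–C10 (ring A = C1–C5 and C10, ring B = C5–C10), C11 is the exocyclic carbon on C9, and β denotes the face that carries the C10 methyl group.

## Analysis of the target

Target 19 is a sesquiterpene hydroxyquinone. A trans-fused decalin carries an exocyclic methylene on C4, and C9 is linked through C11H2 to a 2-hydroxy-5-methoxy-1,4-benzoquinone. There are four stereocentres: C5 (H, α), C8 (CH3, β), C9 (CH3 β, C11 α) and C10 (CH3, β), i.e. (5S,8S,9R,10S). C9 and C10 are adjacent quaternary carbons, and all three methyl groups sit on one face. With ring B as a chair the C8 and C10 methyls are 1,3-diaxial, so this array is strained and has to be fixed kinetically, not by equilibration.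

The quinone is a vinylogous acid and ester that will not tolerate organometallic reagents, hydrides, tin radicals or fluoride, so it has to appear last. The 1,1-disubstituted C4 alkene migrates under acid and would not survive a hydrogenation or a radical at C11. C5–H becomes epimerisable whenever C4 is a carbonyl, and the cis-fused epimer is probably not the less stable one.

The hard part is the C8–C9–C10 triad with its vicinal quaternary centres, set in the right sense relative to C5. The strategy rests on one observation about ring B:

- C8 and C9 each carry a methyl group, cis to one another, and C9 carries one further carbon (C11). This is the pattern of (E)-2-methylbut-2-enal 6.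
- The other four ring B carbons (C10, C5, C6, C7) form a diene that is already anchored in ring A, with the methyl on C10.

## Retrosynthetic reasoning

**Quinone oxygens.** 19 is traced to the symmetric 2,5-dimethoxyquinone 18 by hydrolysis of one vinylogous ester, and 18 to the tetramethoxyarene 17 by oxidative demethylation. This keeps the quinone out of the route until two steps from the end. The forward steps must spare the C4 methylene and must distinguish two methoxy groups.

**C4 methylene.** 17 is cut to ketone 16, alcohol 15 and silyl ether 14. The methylene is carried as an oxygen for two reasons. An exocyclic alkene would be reduced in the hydrogenation and would trap a C11 radical by 5-exo closure. The C4 oxygen is also the stereocontrol element of the cycloaddition. The forward methylenation must not epimerise C5.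

**C11–aryl bond.** 14 comes from xanthate 13 and carbinol 11, and 11 from aldehyde 8 and aryllithium 10, which is made from arene 9. The whole oxygenated ring arrives in one piece from a symmetric arene, and the formyl group left on C9 by the cycloaddition is put to use. The forward steps are an addition to a neopentyl aldehyde and removal of the benzylic oxygen without a cationic rearrangement.

**C5–H.** 8 is traced to octalin 7 by addition of hydrogen across C5=C6. The stereocentre is set by the face of approach, which is what the analysis demands.

**Ring B (key disconnection).** 7 is cut at C7–C8 and C9–C10 into diene 5 and enal 6. Any other pair of ring B bonds would leave one of the vicinal quaternary centres to be made by alkylation or conjugate addition at a fully substituted carbon. This cut makes both in one pericyclic event from an alkene of fixed geometry. It gains ring B, two C–C bonds and the centres C8, C9 and C10. The forward reaction needs ortho regiochemistry, endo topology and attack on the α face.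

**Diene.** 5 is traced to iodide 4 by palladium-catalysed vinylation at C5, 4 to alcohol 3 by silylation, 3 to iodoenone 2 by enantioselective reduction, and 2 to enone 1 by α-iodination. The iodine serves twice: as the large group that makes the reduction selective, and as the handle for the vinyl group.

## Alternatives that were turned down

**Alternative 1:** an intramolecular Diels–Alder reaction that closes both rings.
- Disconnection: C5–C10 and C8–C9 are cut, giving the acyclic trienal A2, which already carries the tetramethoxybenzyl group on C9.
- Forward key step: on heating or with Me2AlCl, the E,E-diene of A2 adds to its tetrasubstituted enal and gives the trans-fused octalin A1.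
- For it: both rings and all four stereocentres come from one step, the ring fusion is set directly, and no aryl nucleophile has to attack a hindered aldehyde. On these points it is stronger than the chosen route.
- Against it: the dienophile is a tetrasubstituted enal whose E geometry must be made and kept; the C5–C10 bond forms at a fully substituted carbon; the C9 formyl group of A1 has to be reduced to a methyl at a neopentyl centre; and the C6=C7 alkene still has to be hydrogenated. A2 needs a long linear assembly.
- Comparison: the chosen route offers a short convergent approach from a commercial, geometrically fixed dienophile, and the formyl group it leaves is used to attach the arene and not removed.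

**Alternative 2:** a gold-catalysed Conia-ene closure of ring A.
- Disconnection: C4–C5 is cut, giving the monocyclic silyl enol ether A4 with a pentynyl chain on C10.
- Forward key step: Ph3PAuCl/AgBF4 with methanol activates the alkyne, and the enol ether carbon C5 attacks C4 (6-exo-dig) to give the methylene decalinone A3.
- For it: the exocyclic methylene arises directly, so no C4 ketone with an epimerisable C5 neighbour is ever handled. On this point it is stronger.
- Against it: A4 must already contain the C8–C9–C10 triad, so the real problem is untouched. Its enol ether must be formed regioselectively toward the carbon next to quaternary C10. The ring fusion is decided in the closure. A3 is a β,γ-unsaturated ketone whose C6 oxygen must be removed without moving the alkene into conjugation.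
- Comparison: the chosen route makes the triad in its key step and pays with three routine steps for the methylene.

**Alternative 3:** de novo construction of the quinone from a squarate-derived cyclobutenone.
- Disconnection: one C–C bond of the six-membered ring is cut, giving the 4-hydroxy-4-(2-methoxyvinyl)cyclobutenone A6.
- Forward key step: heating in toluene opens A6 to a dienylketene, which electrocyclises to the hydroquinone A5.
- For it: the two oxygens are differentiated from the start (tert-butoxy against methoxy), and the conditions are neutral. It is stronger than the chosen final hydrolysis on regiochemistry.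
- Against it: A6 requires a C11 nucleophile on the neopentyl carbon next to quaternary C9, which is hard to generate. The ring is built in several linear steps at the end of the route. The decalin is not addressed at all.
- Comparison: the chosen route attaches a complete symmetric arene in one step and reaches the quinone in two more.

Key step: step 5

Assumptions on the chemistry: the sense of induction in step 2 follows the usual oxazaborolidine model with the iodoalkenyl arm as the large group. The C11 carbinol configuration in 11 to 13 is not controlled and is erased in step 9.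

## Route

Step 1
Reactants: 1 3-methylcyclohex-2-en-1-one
Product: 2 2-iodo-3-methylcyclohex-2-en-1-one
Conditions: I2, pyridine, 4-(dimethylamino)pyridine (cat.), CH2Cl2, rt
Reagents that add atoms: iodine, II
Why: α-Iodination of an enone by conjugate addition of the amine, iodination of the enolate and E1cB loss of the amine; the β-methyl slows the first event, hence the nucleophilic catalyst; no stereocentre is formed.

Step 2
Reactants: 2 2-iodo-3-methylcyclohex-2-en-1-one
Product: 3 (S)-2-iodo-3-methylcyclohex-2-en-1-ol
Conditions: (R)-1-methyl-3,3-diphenyltetrahydro-1H,3H-pyrrolo[1,2-c][1,3,2]oxazaborole (0.2 equiv), BH3·SMe2, THF, −10 °C; MeOH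
Reagents that add atoms: none
Why: Corey–Bakshi–Shibata reduction; the iodoalkenyl arm acts as the large group and the ring CH2 as the small one, so hydride is delivered to the face that gives the S carbinol, the future C4.

Step 3
Reactants: 3 (S)-2-iodo-3-methylcyclohex-2-en-1-ol
Product: 4 (S)-tert-butyl[(2-iodo-3-methylcyclohex-2-en-1-yl)oxy]dimethylsilane
Conditions: TBSCl, imidazole, DMF, rt
Reagents that add atoms: tert-butyldimethylsilyl chloride, CC(C)(C)[Si](C)(C)Cl
Why: Standard silylation of a secondary allylic alcohol; the bulky ether later shields one face of the diene and keeps the hydroxyl out of the coupling.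

Step 4
Reactants: 4 (S)-tert-butyl[(2-iodo-3-methylcyclohex-2-en-1-yl)oxy]dimethylsilane
Product: 5 (S)-tert-butyl[(2-ethenyl-3-methylcyclohex-2-en-1-yl)oxy]dimethylsilane
Conditions: tributyl(vinyl)stannane, Pd(PPh3)4 (5 mol %), CuI, CsF, DMF, 45 °C
Reagents that add atoms: tributyl(vinyl)stannane, C=C[Sn](CCCC)(CCCC)CCCC
Why: Stille coupling of an alkenyl iodide with retention of the ring alkene; copper and fluoride speed the transmetalation at the doubly flanked carbon; the C4 stereocentre is not touched.

Step 5
Reactants: 5 (S)-tert-butyl[(2-ethenyl-3-methylcyclohex-2-en-1-yl)oxy]dimethylsilane, 6 (E)-2-methylbut-2-enal (tiglaldehyde)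
Product: 7 4β-(tert-butyldimethylsilyloxy)-8β,9β,10β-trimethyl-Δ5-octalin-9α-carbaldehyde (4S,8S,9R,10S)
Conditions: 6 (3 equiv), EtAlCl2 (0.5 equiv, premixed with 6), CH2Cl2, −78 to −20 °C
Reagents that add atoms: none
Why: EtAlCl2 binds the formyl oxygen of s-trans 6, lowers its LUMO and polarises it toward C8, and the complex adds to the s-cis conformer of 5 in a concerted but strongly asynchronous Lewis-acid-promoted Diels–Alder reaction, the known way from 2-methyl-1-vinylcyclohexenes to angular-methyl decalins. Ring B closes as a cyclohexene by suprafacial [4+2] cycloaddition: C7–C8 forms first between the unsubstituted diene terminus (largest HOMO coefficient) and the enal β-carbon, the congested C9–C10 bond follows, and this fixes the ortho orientation and leaves C5=C6. C8 relative to C9 is set by the E geometry of 6, which is transferred suprafacially and puts the two methyls cis. C9 relative to C10 is set by the endo topology: the complexed formyl group lies under C5, ends cis to C1 (the outside group on C10) and trans to the inside methyl, so the C9 and C10 methyls are cis. The absolute sense comes from C4: the silyloxy group, held pseudoaxial by allylic strain against the vinyl group, closes the β face, 6 adds to the α face and the C10 methyl ends β. The step needs regio-, endo and facial selectivity; the first and the third are secured by the diene substitution and the C4 centre, whereas the endo preference rests only on the secondary interactions of the complexed formyl group and is opposed by contact between the exo α-methyl of 6 and the inside C10 methyl. Keeping the Lewis acid below one equivalent with excess 6 leaves no free EtAlCl2 to ionise the allylic silyl ether, and its ethyl group removes adventitious protons.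

Step 6
Reactants: 7 4β-(tert-butyldimethylsilyloxy)-8β,9β,10β-trimethyl-Δ5-octalin-9α-carbaldehyde
Product: 8 4β-(tert-butyldimethylsilyloxy)-8β,9β,10β-trimethyl-5α-decalin-9α-carbaldehyde (4S,5R,8S,9R,10S)
Conditions: H2 (3 bar), Pd/C, EtOAc, rt
Reagents that add atoms: none
Why: Heterogeneous syn hydrogenation of the trisubstituted C5=C6 alkene; the β face is closed by the axial C10 methyl and the pseudoaxial C4 silyloxy group, so hydrogen should arrive from the α face and give the trans ring fusion, as in the reduction of Δ5 steroids; the neopentyl aldehyde should not be reduced under these conditions.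

Step 7
Reactants: 8 4β-(tert-butyldimethylsilyloxy)-8β,9β,10β-trimethyl-5α-decalin-9α-carbaldehyde, 9 1,2,4,5-tetramethoxybenzene
Product: 11 (2,3,5,6-tetramethoxyphenyl)[4β-(tert-butyldimethylsilyloxy)-8β,9β,10β-trimethyl-5α-decalin-9α-yl]methanol (C11 epimers), via 2,3,5,6-tetramethoxyphenyllithium 10 (not isolated)
Conditions: 9, n-BuLi, THF, 0 °C; then 8, −78 °C to rt; aq NH4Cl
Reagents that add atoms: none
Why: Directed ortho-lithiation of 9 between two methoxy groups gives 10, which adds 1,2 to the non-enolisable aldehyde; the new C11 carbinol centre is not controlled and does not matter.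

Step 8
Reactants: 11 (2,3,5,6-tetramethoxyphenyl)[4β-(tert-butyldimethylsilyloxy)-8β,9β,10β-trimethyl-5α-decalin-9α-yl]methanol
Product: 13 S-methyl xanthate of 11 (O-alkyl S-methyl dithiocarbonate at C11), via potassium xanthate salt 12 (not isolated)
Conditions: KN(SiMe3)2, THF, −78 to 0 °C; CS2; MeI, 0 °C to rt
Reagents that add atoms: carbon disulfide, S=C=S; iodomethane, CI
Why: First half of the Barton–McCombie deoxygenation: the alkoxide adds to CS2 and the dithiocarbonate 12 is methylated on sulfur; C9 is quaternary, so no Chugaev elimination is possible.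

Step 9
Reactants: 13 S-methyl xanthate of 11
Product: 14 4β-(tert-butyldimethylsilyloxy)-8β,9β,10β-trimethyl-9α-(2,3,5,6-tetramethoxybenzyl)-5α-decalin
Conditions: Bu3SnH, azobisisobutyronitrile (cat.), toluene, 110 °C
Reagents that add atoms: none
Why: Barton–McCombie radical deoxygenation: the stannyl radical adds to the thiocarbonyl, β-scission gives the benzylic C11 radical, and this abstracts hydrogen from the stannane; unlike a cation at C11, the radical does not provoke 1,2-shifts from quaternary C9, and no alkene is present to trap it.

Step 10
Reactants: 14 4β-(tert-butyldimethylsilyloxy)-8β,9β,10β-trimethyl-9α-(2,3,5,6-tetramethoxybenzyl)-5α-decalin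
Product: 15 8β,9β,10β-trimethyl-9α-(2,3,5,6-tetramethoxybenzyl)-5α-decalin-4β-ol
Conditions: Bu4NF, THF, 50 °C
Reagents that add atoms: none
Why: Fluoride cleavage of the silyl ether; the axial ether is hindered by the C10 methyl, hence the gentle heating; nothing else in 14 is sensitive to fluoride.

Step 11
Reactants: 15 8β,9β,10β-trimethyl-9α-(2,3,5,6-tetramethoxybenzyl)-5α-decalin-4β-ol
Product: 16 8β,9β,10β-trimethyl-9α-(2,3,5,6-tetramethoxybenzyl)-5α-decalin-4-one
Conditions: Dess–Martin periodinane, NaHCO3, CH2Cl2, 0 °C to rt
Reagents that add atoms: none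
Why: Dess–Martin oxidation of a secondary alcohol under buffered, non-basic conditions, chosen so that the now enolisable C5–H is not epimerised; the electron-rich arene is left alone.

Step 12
Reactants: 16 8β,9β,10β-trimethyl-9α-(2,3,5,6-tetramethoxybenzyl)-5α-decalin-4-one
Product: 17 8β,9β,10β-trimethyl-4-methylidene-9α-(2,3,5,6-tetramethoxybenzyl)-5α-decalin
Conditions: Cp2Ti(μ-Cl)(μ-CH2)AlMe2, pyridine, THF/toluene, −40 to 0 °C
Reagents that add atoms: Tebbe reagent Cp2Ti(μ-Cl)(μ-CH2)AlMe2, C[Al-]1(C)C[Ti]([Cl+]1)(C1C=CC=C1)C1C=CC=C1
Why: Tebbe methylenation through a titanium methylidene and an oxatitanacyclobutane; the reagent is not basic, so the C5 centre next to the carbonyl is expected to survive where a phosphorus ylide could epimerise it.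

Step 13
Reactants: 17 8β,9β,10β-trimethyl-4-methylidene-9α-(2,3,5,6-tetramethoxybenzyl)-5α-decalin
Product: 18 2,5-dimethoxy-3-{[(1R,2S,4aS,8aS)-1,2,8a-trimethyl-5-methylidenedecahydronaphthalen-1-yl]methyl}cyclohexa-2,5-diene-1,4-dione
Conditions: (NH4)2Ce(NO3)6, MeCN/H2O, 0 °C
Reagents that add atoms: water, O
Why: Oxidative demethylation of a para-dimethoxyarene by tetravalent cerium (arene radical cation, ipso attack of water, loss of methanol); the two para pairs of methoxy groups are related by the mirror plane of the arene, so a single quinone results; the 1,1-disubstituted alkene should survive the short, cold exposure.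

Step 14
Reactants: 18 2,5-dimethoxy-3-{[(1R,2S,4aS,8aS)-1,2,8a-trimethyl-5-methylidenedecahydronaphthalen-1-yl]methyl}cyclohexa-2,5-diene-1,4-dione
Product: 19 2-hydroxy-5-methoxy-3-{[(1R,2S,4aS,8aS)-1,2,8a-trimethyl-5-methylidenedecahydronaphthalen-1-yl]methyl}cyclohexa-2,5-diene-1,4-dione (target)
Conditions: aq KOH, MeOH/THF, rt; then 1 M HCl
Reagents that add atoms: potassium hydroxide, [K+].[OH-]
Why: Addition–elimination of hydroxide at a vinylogous ester, the regioselective saponification known for 3-alkyl-2,5-dimethoxybenzoquinones; the C2 methoxy group is wedged between the C1 carbonyl and the side chain, is twisted out of conjugation and is the more electrophilic, and the vinylogous carboxylate formed resists a second substitution.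

## Compound list

1 | 3-methylcyclohex-2-en-1-one | CC1=CC(=O)CCC1 | starting material
2 | 2-iodo-3-methylcyclohex-2-en-1-one | CC1=C(I)C(=O)CCC1 | intermediate
3 | (S)-2-iodo-3-methylcyclohex-2-en-1-ol | IC1=C(C)CCC[C@@H]1O | intermediate
4 | (S)-tert-butyl[(2-iodo-3-methylcyclohex-2-en-1-yl)oxy]dimethylsilane | IC1=C(C)CCC[C@@H]1O[Si](C)(C)C(C)(C)C | intermediate
5 | (S)-tert-butyl[(2-ethenyl-3-methylcyclohex-2-en-1-yl)oxy]dimethylsilane | C=CC1=C(C)CCC[C@@H]1O[Si](C)(C)C(C)(C)C | intermediate
6 | (E)-2-methylbut-2-enal (tiglaldehyde) | C/C=C(\C)C=O | starting material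
7 | 4β-(tert-butyldimethylsilyloxy)-8β,9β,10β-trimethyl-Δ5-octalin-9α-carbaldehyde | CC(C)(C)[Si](C)(C)O[C@H]1CCC[C@@]2(C)C1=CC[C@H](C)[C@@]2(C)C=O | intermediate
8 | 4β-(tert-butyldimethylsilyloxy)-8β,9β,10β-trimethyl-5α-decalin-9α-carbaldehyde | CC(C)(C)[Si](C)(C)O[C@H]1CCC[C@@]2(C)[C@H]1CC[C@H](C)[C@@]2(C)C=O | intermediate
9 | 1,2,4,5-tetramethoxybenzene | COc1cc(OC)c(OC)cc1OC | starting material
10 | 2,3,5,6-tetramethoxyphenyllithium | [Li]c1c(OC)c(OC)cc(OC)c1OC | intermediate (not isolated)
11 | (2,3,5,6-tetramethoxyphenyl)[4β-(tert-butyldimethylsilyloxy)-8β,9β,10β-trimethyl-5α-decalin-9α-yl]methanol, C11 not defined | CC(C)(C)[Si](C)(C)O[C@H]1CCC[C@@]2(C)[C@H]1CC[C@H](C)[C@@]2(C)C(O)c1c(OC)c(OC)cc(OC)c1OC | intermediate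
12 | potassium xanthate (O-alkyl dithiocarbonate) of 11 | CC(C)(C)[Si](C)(C)O[C@H]1CCC[C@@]2(C)[C@H]1CC[C@H](C)[C@@]2(C)C(OC(=S)[S-])c1c(OC)c(OC)cc(OC)c1OC.[K+] | intermediate (not isolated)
13 | S-methyl xanthate of 11 | CC(C)(C)[Si](C)(C)O[C@H]1CCC[C@@]2(C)[C@H]1CC[C@H](C)[C@@]2(C)C(OC(=S)SC)c1c(OC)c(OC)cc(OC)c1OC | intermediate
14 | 4β-(tert-butyldimethylsilyloxy)-8β,9β,10β-trimethyl-9α-(2,3,5,6-tetramethoxybenzyl)-5α-decalin | CC(C)(C)[Si](C)(C)O[C@H]1CCC[C@@]2(C)[C@H]1CC[C@H](C)[C@@]2(C)Cc1c(OC)c(OC)cc(OC)c1OC | intermediate
15 | 8β,9β,10β-trimethyl-9α-(2,3,5,6-tetramethoxybenzyl)-5α-decalin-4β-ol | O[C@H]1CCC[C@@]2(C)[C@H]1CC[C@H](C)[C@@]2(C)Cc1c(OC)c(OC)cc(OC)c1OC | intermediate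
16 | 8β,9β,10β-trimethyl-9α-(2,3,5,6-tetramethoxybenzyl)-5α-decalin-4-one | O=C1CCC[C@@]2(C)[C@H]1CC[C@H](C)[C@@]2(C)Cc1c(OC)c(OC)cc(OC)c1OC | intermediate
17 | 8β,9β,10β-trimethyl-4-methylidene-9α-(2,3,5,6-tetramethoxybenzyl)-5α-decalin | C=C1CCC[C@@]2(C)[C@H]1CC[C@H](C)[C@@]2(C)Cc1c(OC)c(OC)cc(OC)c1OC | intermediate
18 | 2,5-dimethoxy-3-{[(1R,2S,4aS,8aS)-1,2,8a-trimethyl-5-methylidenedecahydronaphthalen-1-yl]methyl}cyclohexa-2,5-diene-1,4-dione | C=C1CCC[C@@]2(C)[C@H]1CC[C@H](C)[C@@]2(C)CC1=C(OC)C(=O)C=C(OC)C1=O | intermediate
19 | 2-hydroxy-5-methoxy-3-{[(1R,2S,4aS,8aS)-1,2,8a-trimethyl-5-methylidenedecahydronaphthalen-1-yl]methyl}cyclohexa-2,5-diene-1,4-dione | C=C1CCC[C@@]2(C)[C@H]1CC[C@H](C)[C@@]2(C)CC1=C(O)C(=O)C=C(OC)C1=O | target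

Total step count: 14. Longest linear sequence: 14 steps (1 to 19); 6 and 9 enter as purchased.

## Least certain steps

**Step 5 (key step).** Three things can go wrong.
- The inside methyl on C10 twists the diene out of the s-cis geometry. The cycloaddition may then be so slow that ionisation of the allylic silyl ether and oligomerisation of the diene overtake it.
- The endo preference may erode or invert. The exo α-methyl of 6 meets the inside C10 methyl much as it meets the bridge of cyclopentadiene, and that would give the C8/C9 epimeric pair.
- The adduct may undergo a Lewis-acid carbonyl-ene closure onto C5=C6.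

Fallback, from 5, returning at 14: the C9 quaternary centre is completed after the cycloaddition instead of in it. Diene 5 is combined under the same Lewis acid with (E)-but-2-enal, a more reactive dienophile whose endo preference is not opposed by an α-substituent. This should give the 9-unsubstituted octalin aldehyde F1, which is hydrogenated to the trans-decalin aldehyde F2. In parallel, 10 is formylated with DMF to 2,3,5,6-tetramethoxybenzaldehyde F3, reduced with NaBH4 to (2,3,5,6-tetramethoxyphenyl)methanol F4 and converted with PBr3 into 2,3,5,6-tetramethoxybenzyl bromide F5. The potassium enolate of F2 (KOt-Bu, THF) is alkylated on carbon by F5 from the α face, since the β face is closed by the two flanking axial methyls on C8 and C10. This gives the 9α-benzyl 9β-formyl decalin F6. Its hydrazone F7 (N2H4·H2O, EtOH) is reduced with KOt-Bu in DMSO (Wolff–Kishner, Cram variant), which turns the β-formyl group into the C9 methyl and delivers 14.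

**Step 6.** Facial selectivity may be poor, the alkene may migrate toward the silyl enol ether position, or the allylic C–O bond may be hydrogenolysed on palladium.

Fallback, from 7, returning at 8: the aldehyde is reduced with NaBH4 to the Δ5 primary alcohol F8. The C11 hydroxyl, held on the α face, then directs [Ir(cod)(PCy3)(py)]PF6/H2 in CH2Cl2 to that face and gives the saturated alcohol F9. Dess–Martin oxidation returns 8.

**Step 7.** The addition may be incomplete because the formyl group sits between two fully substituted carbons and the nucleophile has two ortho methoxy groups; on warming, 10 may decompose before it adds.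

Fallback, from 7 and 10, returning at 11: the order is changed. 10 is added to the flatter octalin aldehyde 7, which lacks the axial C5 hydrogen, to give the unsaturated carbinol F10. The alkene is then reduced by hydroxyl-directed hydrogenation with [Ir(cod)(PCy3)(py)]PF6/H2, which gives 11.

**Step 12.** C5 may epimerise through the C4 enol(ate); the cis-fused ketone relieves the 1,3-diaxial methyl pair and may be the more stable. The olefination may also stall at the hindered carbonyl.

Fallback, from 16, returning at 17: a Peterson sequence. Me3SiCH2Li, premixed with anhydrous CeCl3 to suppress enolisation, adds to 16 and gives the β-hydroxysilane F11. KH in THF then eliminates it to 17.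

**Step 14.** Regiocontrol may be lost through attack at the unhindered C5 position, or hydrolysis may run on to the bis-hydroxyquinone.

Fallback, from 18, returning at 19: both methoxy groups are hydrolysed with excess aqueous LiOH to the 2,5-dihydroxyquinone F12. One equivalent of Me3SiCHN2 in MeOH/toluene at 0 °C then methylates the less hindered C5 hydroxyl, remote from the side chain. The regioisomer would have to be separated.

## Further compounds

F1 | step 5 | 4β-(tert-butyldimethylsilyloxy)-8β,10β-dimethyl-Δ5-octalin-9α-carbaldehyde | CC(C)(C)[Si](C)(C)O[C@H]1CCC[C@@]2(C)C1=CC[C@H](C)[C@H]2C=O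
F2 | step 5 | 4β-(tert-butyldimethylsilyloxy)-8β,10β-dimethyl-5α-decalin-9α-carbaldehyde | CC(C)(C)[Si](C)(C)O[C@H]1CCC[C@@]2(C)[C@H]1CC[C@H](C)[C@H]2C=O
F3 | step 5 | 2,3,5,6-tetramethoxybenzaldehyde | O=Cc1c(OC)c(OC)cc(OC)c1OC
F4 | step 5 | (2,3,5,6-tetramethoxyphenyl)methanol | OCc1c(OC)c(OC)cc(OC)c1OC
F5 | step 5 | 2,3,5,6-tetramethoxybenzyl bromide | BrCc1c(OC)c(OC)cc(OC)c1OC
F6 | step 5 | 4β-(tert-butyldimethylsilyloxy)-8β,10β-dimethyl-9α-(2,3,5,6-tetramethoxybenzyl)-5α-decalin-9β-carbaldehyde | CC(C)(C)[Si](C)(C)O[C@H]1CCC[C@@]2(C)[C@H]1CC[C@H](C)[C@@]2(C=O)Cc1c(OC)c(OC)cc(OC)c1OC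
F7 | step 5 | hydrazone of F6 | CC(C)(C)[Si](C)(C)O[C@H]1CCC[C@@]2(C)[C@H]1CC[C@H](C)[C@@]2(C=NN)Cc1c(OC)c(OC)cc(OC)c1OC
F8 | step 6 | [4β-(tert-butyldimethylsilyloxy)-8β,9β,10β-trimethyl-Δ5-octalin-9α-yl]methanol | CC(C)(C)[Si](C)(C)O[C@H]1CCC[C@@]2(C)C1=CC[C@H](C)[C@@]2(C)CO
F9 | step 6 | [4β-(tert-butyldimethylsilyloxy)-8β,9β,10β-trimethyl-5α-decalin-9α-yl]methanol | CC(C)(C)[Si](C)(C)O[C@H]1CCC[C@@]2(C)[C@H]1CC[C@H](C)[C@@]2(C)CO
F10 | step 7 | (2,3,5,6-tetramethoxyphenyl)[4β-(tert-butyldimethylsilyloxy)-8β,9β,10β-trimethyl-Δ5-octalin-9α-yl]methanol, C11 not defined | CC(C)(C)[Si](C)(C)O[C@H]1CCC[C@@]2(C)C1=CC[C@H](C)[C@@]2(C)C(O)c1c(OC)c(OC)cc(OC)c1OC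
F11 | step 12 | 8β,9β,10β-trimethyl-9α-(2,3,5,6-tetramethoxybenzyl)-4-[(trimethylsilyl)methyl]-5α-decalin-4-ol, C4 not defined | C[Si](C)(C)CC1(O)CCC[C@@]2(C)[C@H]1CC[C@H](C)[C@@]2(C)Cc1c(OC)c(OC)cc(OC)c1OC
F12 | step 14 | 2,5-dihydroxy-3-{[(1R,2S,4aS,8aS)-1,2,8a-trimethyl-5-methylidenedecahydronaphthalen-1-yl]methyl}cyclohexa-2,5-diene-1,4-dione | C=C1CCC[C@@]2(C)[C@H]1CC[C@H](C)[C@@]2(C)CC1=C(O)C(=O)C=C(O)C1=O
A1 | alternative 1 | trans-fused Δ6-octalin with 4α-silyloxy, 9β-formyl and 9α-(2,3,5,6-tetramethoxybenzyl) groups | CC(C)(C)[Si](C)(C)O[C@@H]1CCC[C@@]2(C)[C@H]1C=C[C@H](C)[C@@]2(C=O)Cc1c(OC)c(OC)cc(OC)c1OC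
A2 | alternative 1 | (2E,8E,10E)-7-(tert-butyldimethylsilyloxy)-3-methyl-2-(2,3,5,6-tetramethoxybenzyl)dodeca-2,8,10-trienal, R at the silyloxy carbon | C/C=C/C=C/[C@H](O[Si](C)(C)C(C)(C)C)CCC/C(C)=C(/C=O)Cc1c(OC)c(OC)cc(OC)c1OC
A3 | alternative 2 | 8β,9β,10β-trimethyl-4-methylidene-9α-(2,3,5,6-tetramethoxybenzyl)-5α-decalin-6-one | C=C1CCC[C@@]2(C)[C@H]1C(=O)C[C@H](C)[C@@]2(C)Cc1c(OC)c(OC)cc(OC)c1OC
A4 | alternative 2 | tert-butyldimethylsilyl enol ether of the 3-(pent-4-ynyl)-3,4,5-trimethyl-4-(2,3,5,6-tetramethoxybenzyl)cyclohexanone | C#CCCC[C@@]1(C)C=C(O[Si](C)(C)C(C)(C)C)C[C@H](C)[C@@]1(C)Cc1c(OC)c(OC)cc(OC)c1OC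
A5 | alternative 3 | 3-tert-butoxy-5-methoxy-2-(decalinylmethyl)benzene-1,4-diol carrying the decalin of 19 | C=C1CCC[C@@]2(C)[C@H]1CC[C@H](C)[C@@]2(C)Cc1c(OC(C)(C)C)c(O)cc(OC)c1O
A6 | alternative 3 | 3-tert-butoxy-4-hydroxy-4-(2-methoxyvinyl)-2-(decalinylmethyl)cyclobut-2-en-1-one carrying the decalin of 19, carbinol centre and enol ether geometry not defined | C=C1CCC[C@@]2(C)[C@H]1CC[C@H](C)[C@@]2(C)CC1=C(OC(C)(C)C)C(O)(C=COC)C1=O
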